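Ring B is disconnected at C6–C7. The tetrasubstituted C8=C9 alkene with its C11 branch is read as a masked β-keto ester (C8 ketone, C11 ester on C9), which makes C7 an α-keto radical site; C5, flanked by the quaternary carbons C4 and C10, is offered as an exocyclic C5=C6 methylene. The precursor is thus a monocyclic γ-chloro β-keto ester on ring A. One tin hydride step closes ring B by 6-endo attack of the C7 radical on C6 and sets the trans ring fusion at C5 by hydrogen delivery anti to the C10 methyl, itself fixed by a palladium-catalysed asymmetric allylation. The side chain follows by dianion alkylation, silicon-tethered metathesis and Bestmann butenolide closure.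

Key step: step 6

Remark on numbering: terpenoid numbering is used: ring A = C1–C5 and C10 (gem-dimethyl at C4, methyl at C10), ring B = C5–C10 (methyl at C8), side chain C11–C15, butenolide C16–C19 (C19 carbonyl). Dec = (4aS,8aS)-2,5,5,8a-tetramethyl-3,4,4a,5,6,7,8,8a-octahydronaphthalen-1-yl, attached through C9.

Remark on the chemistry (assumptions): ketone 1 is used as the racemate because its only stereocentre is erased in step 1. The senses of induction in steps 2 and 14 are assigned by analogy with these catalyst families; the other antipode of ligand or acid would be taken if the opposite sense were found. Minor enantiomers carried from steps 2 and 14 should become separable as diastereomers at compound 31.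

Step 1
Reactants: 1 2,2,6-trimethylcyclohexan-1-one; 2 allyl chloroformate
Product: 4 prop-2-en-1-yl 2,6,6-trimethylcyclohex-1-en-1-yl carbonate, via lithium enolate 3 (not isolated)
Conditions: LiHMDS, THF, 0 °C; then 2, −78 → 25 °C
Reagents that add atoms: none
Why: The ketone has a single enolisable position, so one enolate forms and is O-acylated by the chloroformate (enol carbonate formation).

Step 2
Reactants: 4 prop-2-en-1-yl 2,6,6-trimethylcyclohex-1-en-1-yl carbonate
Product: 5 (2R)-2,6,6-trimethyl-2-(prop-2-en-1-yl)cyclohexan-1-one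
Conditions: Pd2(dba)3 (2.5 mol %), (R)-t-Bu-PHOX (6 mol %), THF, 25 °C
Reagents that add atoms: none
Why: Decarboxylative asymmetric allylic alkylation (Tsuji allylation), in which loss of CO2 gives an allyl palladium enolate and C–C bond formation inside the chiral PHOX pocket sets the quaternary centre C10, the (R)-ligand being expected to give the (R)-ketone as the mirror image of the (S)-ligand to (S)-ketone pairing of this substrate class.

Step 3
Reactants: 5 (2R)-2,6,6-trimethyl-2-(prop-2-en-1-yl)cyclohexan-1-one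
Product: 7 methyl 2-[(1R)-1,3,3-trimethyl-2-oxocyclohexyl]acetate, via keto aldehyde 6 (not isolated)
Conditions: O3, NaOH (2.5 M in MeOH), CH2Cl2, −78 °C
Reagents that add atoms: ozone, [O-][O+]=O; methanol, CO
Why: Ozonolysis in methanolic NaOH cleaves the terminal alkene and oxidises the hemiacetal of aldehyde 6 to the methyl ester with loss of one carbon, while the ketone, having no α-hydrogen, is inert to the base.

Step 4
Reactants: 7 methyl 2-[(1R)-1,3,3-trimethyl-2-oxocyclohexyl]acetate
Product: 8 methyl 2-[(1R)-1,3,3-trimethyl-2-methylidenecyclohexyl]acetate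
Conditions: Zn, CH2Br2, TiCl4, THF/CH2Cl2, 0 → 25 °C
Reagents that add atoms: dibromomethane, BrCBr
Why: Takai–Lombardo methylenation, whose non-basic titanium–zinc methylene reagent olefinates hindered ketones and leaves esters untouched, installs C6 as the exocyclic C5=C6 methylene.

Step 5
Reactants: 8 methyl 2-[(1R)-1,3,3-trimethyl-2-methylidenecyclohexyl]acetate; 9 chloroacetyl chloride
Product: 11 methyl 4-chloro-3-oxo-2-[(1R)-1,3,3-trimethyl-2-methylidenecyclohexyl]butanoate, via lithium ester enolate 10 (not isolated)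
Conditions: LDA, THF, −78 °C; then inverse addition to 9 (1.5 equiv), THF, −78 °C
Reagents that add atoms: none
Why: Claisen-type C-acylation of the lithium ester enolate by the acid chloride, run by inverse addition at low temperature to outrun O-acylation and proton transfer, gives the γ-chloro β-keto ester, and the new centre at C9 is of no consequence because it becomes sp2 in step 7.

Step 6
Reactants: 11 methyl 4-chloro-3-oxo-2-[(1R)-1,3,3-trimethyl-2-methylidenecyclohexyl]butanoate
Product: 14 methyl (4aS,8aS)-5,5,8a-trimethyl-2-oxodecahydronaphthalene-1-carboxylate, via C7 α-keto radical 12 (not isolated), via C5 tertiary radical 13 (not isolated)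
Conditions: Bu3SnH (1.3 equiv, syringe pump), AIBN (0.2 equiv), PhH (0.01 M), 80 °C
Reagents that add atoms: none
Why: Tin hydride radical chain reaction whose closest known type is the 6-endo cyclisation of 2-oxo-5-hexenyl (α-keto) radicals: Bu3Sn• abstracts chlorine from 11 to give the electrophilic primary radical 12 at C7. Radical 12 adds to the electron-rich exocyclic C5=C6 alkene at its unsubstituted terminus C6, forming the C6–C7 bond and closing ring B (C5 to C10) in the 6-endo-trig mode. The 5-exo alternative would need attack at C5, which is fully substituted and flanked by the quaternary carbons C4 and C10. The tertiary radical 13 at C5 then takes a hydrogen atom from Bu3SnH on the face opposite the axial methyl groups at C10 and C4, so C5 is set by substrate control from C10 and the ring fusion should be trans. The step needs cyclisation to outrun direct reduction of 12 (secured by high dilution and slow stannane addition) and 6-endo to beat 5-exo (secured by the substitution pattern and the polarity match). The C9 centre stays epimerisable and is erased in steps 7 and 8.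

Step 7
Reactants: 14 methyl (4aS,8aS)-5,5,8a-trimethyl-2-oxodecahydronaphthalene-1-carboxylate
Product: 16 methyl (4aS,8aS)-5,5,8a-trimethyl-2-{[(trifluoromethyl)sulfonyl]oxy}-3,4,4a,5,6,7,8,8a-octahydronaphthalene-1-carboxylate, via sodium enolate 15 (not isolated)
Conditions: NaH, Et2O, 0 °C; then Tf2O, 0 °C
Reagents that add atoms: trifluoromethanesulfonic anhydride, O=S(=O)(OS(=O)(=O)C(F)(F)F)C(F)(F)F
Why: O-Triflation of the β-keto ester enolate (enol triflate formation) fixes the enol double bond regiospecifically between C8 and C9.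

Step 8
Reactants: 16 methyl (4aS,8aS)-5,5,8a-trimethyl-2-{[(trifluoromethyl)sulfonyl]oxy}-3,4,4a,5,6,7,8,8a-octahydronaphthalene-1-carboxylate
Product: 17 methyl (4aS,8aS)-2,5,5,8a-tetramethyl-3,4,4a,5,6,7,8,8a-octahydronaphthalene-1-carboxylate
Conditions: MeMgBr, Fe(acac)3 (5 mol %), THF/NMP, −30 °C
Reagents that add atoms: methylmagnesium bromide, C[Mg]Br
Why: Iron-catalysed Kumada-type cross-coupling of the enol triflate installs the C8 methyl with the tetrasubstituted alkene locked at C8=C9 and is fast enough at low temperature to spare the hindered ester.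

Step 9
Reactants: 17 methyl (4aS,8aS)-2,5,5,8a-tetramethyl-3,4,4a,5,6,7,8,8a-octahydronaphthalene-1-carboxylate
Product: 18 Dec-methanol [(4aS,8aS)-2,5,5,8a-tetramethyl-3,4,4a,5,6,7,8,8a-octahydronaphthalen-1-yl]methanol
Conditions: i-Bu2AlH, CH2Cl2, −78 → 0 °C; Rochelle salt work-up
Reagents that add atoms: none
Why: 1,2-Reduction of the hindered enoate by the aluminium hydride gives the allylic alcohol (ester reduction).

Step 10
Reactants: 18 Dec-methanol
Product: 19 (4aS,8aS)-1-(bromomethyl)-2,5,5,8a-tetramethyl-3,4,4a,5,6,7,8,8a-octahydronaphthalene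
Conditions: PBr3, pyridine (cat.), Et2O, 0 °C
Reagents that add atoms: phosphorus tribromide, BrP(Br)Br
Why: PBr3 converts the primary allylic alcohol into the bromide by SN2 displacement, attack at the fully substituted C8 being disfavoured.

Step 11
Reactants: 19 (4aS,8aS)-1-(bromomethyl)-2,5,5,8a-tetramethyl-3,4,4a,5,6,7,8,8a-octahydronaphthalene; 20 2-methylprop-2-en-1-ol
Product: 22 4-Dec-2-methylidenebutan-1-ol, via dilithio dianion 21 (not isolated)
Conditions: 20, n-BuLi (2 equiv), TMEDA, Et2O/hexane, 0 → 25 °C; then 19, THF, −78 → 0 °C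
Reagents that add atoms: none
Why: SN2 alkylation of the allylic dianion, whose two carbon termini are equivalent, by the primary allylic bromide forms the C11–C12 bond and delivers the 1,1-disubstituted allylic alcohol.

Step 12
Reactants: 23 2,2-dimethoxypropane-1,3-diol
Product: 24 3-{[tert-butyl(dimethyl)silyl]oxy}-2,2-dimethoxypropan-1-ol
Conditions: TBSCl (0.5 equiv per diol), imidazole, THF, 0 °C
Reagents that add atoms: tert-butyldimethylsilyl chloride, CC(C)(C)[Si](C)(C)Cl
Why: Statistical monosilylation of the symmetrical diol, used in excess, gives the mono ether (silyl protection).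

Step 13
Reactants: 24 3-{[tert-butyl(dimethyl)silyl]oxy}-2,2-dimethoxypropan-1-ol
Product: 25 3-{[tert-butyl(dimethyl)silyl]oxy}-2,2-dimethoxypropanal
Conditions: TEMPO (cat.), PhI(OAc)2, CH2Cl2, 25 °C
Reagents that add atoms: none
Why: TEMPO-catalysed oxidation gives an aldehyde that has no α-hydrogen and therefore cannot enolise.

Step 14
Reactants: 25 3-{[tert-butyl(dimethyl)silyl]oxy}-2,2-dimethoxypropanal; 26 allylboronic acid pinacol ester
Product: 28 (3R)-1-{[tert-butyl(dimethyl)silyl]oxy}-2,2-dimethoxyhex-5-en-3-ol, via pinacol borate ester 27 (not isolated)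
Conditions: (R)-TRIP [(R)-3,3'-bis(2,4,6-triisopropylphenyl)-1,1'-binaphthyl-2,2'-diyl hydrogen phosphate] (5 mol %), 4 Å MS, toluene, −30 °C; aqueous work-up
Reagents that add atoms: none
Why: Chiral phosphoric acid catalysed allylboration through a closed chair transition state, in which the acid activates the boronate and re-face attack should set C16 as (R) by analogy with aryl and branched aliphatic aldehydes.

Step 15
Reactants: 28 (3R)-1-{[tert-butyl(dimethyl)silyl]oxy}-2,2-dimethoxyhex-5-en-3-ol; 22 4-Dec-2-methylidenebutan-1-ol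
Product: 30 {[(3R)-1-{[tert-butyl(dimethyl)silyl]oxy}-2,2-dimethoxyhex-5-en-3-yl]oxy}(4-Dec-2-methylidenebutoxy)di(propan-2-yl)silane, via chlorosilyl ether 29 (not isolated)
Conditions: 28, iPr2SiCl2 (excess), imidazole, CH2Cl2, 0 °C; evaporation of the excess; then 22, imidazole, DMAP (cat.), CH2Cl2, 25 °C
Reagents that add atoms: dichlorodi(propan-2-yl)silane, CC(C)[Si](Cl)(Cl)C(C)C
Why: Sequential silylation, first of the hindered secondary alcohol with excess dichlorosilane and then of the primary alcohol, builds the unsymmetrical silaketal (temporary silicon tether).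

Step 16
Reactants: 30 acyclic silaketal
Product: 31 (4R,6Z)-4-(2-{[tert-butyl(dimethyl)silyl]oxy}-1,1-dimethoxyethyl)-7-(2-Dec-ethyl)-2,2-di(propan-2-yl)-5,8-dihydro-4H-1,3,2-dioxasilocine
Conditions: second-generation Grubbs catalyst, (H2IMes)(PCy3)Cl2Ru=CHPh (10 mol %), CH2Cl2 (0.002 M), 40 °C
Reagents that add atoms: none
Why: Silicon-tethered ring-closing metathesis between the monosubstituted and the 1,1-disubstituted alkene forms an eight-membered ring in which the new trisubstituted C13=C14 alkene must be ring-cis, so the CH2O group and C15 end up on the same side.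

Step 17
Reactants: 31 eight-membered silaketal
Product: 32 (3R,5Z)-8-Dec-1,3-dihydroxy-6-(hydroxymethyl)oct-5-en-2-one
Conditions: HCl (2 M, aq.), THF, 25 °C
Reagents that add atoms: water, O
Why: Aqueous acid cleaves the silaketal, the primary silyl ether and the dimethyl ketal in one operation (acidic desilylation and ketal hydrolysis), unveiling the α-hydroxy ketone without base that could epimerise C16.

Step 18
Reactants: 32 (3R,5Z)-8-Dec-1,3-dihydroxy-6-(hydroxymethyl)oct-5-en-2-one
Product: 33 (3R,5Z)-1-{[tert-butyl(dimethyl)silyl]oxy}-6-({[tert-butyl(dimethyl)silyl]oxy}methyl)-8-Dec-3-hydroxyoct-5-en-2-one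
Conditions: TBSCl (2.1 equiv), imidazole, DMF, −20 → 0 °C
Reagents that add atoms: tert-butyldimethylsilyl chloride, CC(C)(C)[Si](C)(C)Cl
Why: Silylation should be much faster at the two primary hydroxyl groups than at the secondary α-ketol hydroxyl (selective protection).

Step 19
Reactants: 33 bis-silylated α-ketol; 34 (triphenylphosphoranylidene)ketene
Product: 36 (5R)-4-({[tert-butyl(dimethyl)silyl]oxy}methyl)-5-[(2Z)-3-({[tert-butyl(dimethyl)silyl]oxy}methyl)-5-Dec-pent-2-en-1-yl]furan-2(5H)-one, via acyl ylide 35 (not isolated)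
Conditions: 34 (1.2 equiv), toluene, 90 °C
Reagents that add atoms: none
Why: Bestmann butenolide synthesis, in which the secondary alcohol adds to the ketenylidene ylide and the resulting acyl ylide closes the lactone by intramolecular Wittig reaction with the adjacent ketone (C17=C18), C16 itself not being touched.

Step 20
Reactants: 36 bis-silyl ether of the target
Product: 37 16-epi-luffarin L
Conditions: HF·pyridine, pyridine, THF, 0 → 25 °C
Reagents that add atoms: none
Why: Buffered fluoride desilylation frees both primary alcohols under non-basic conditions that should not epimerise the butenolide γ-centre C16.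

Compound list

1 | 2,2,6-trimethylcyclohexan-1-one (racemic) | CC1CCCC(C)(C)C1=O | starting material
2 | allyl chloroformate | C=CCOC(Cl)=O | starting material
3 | lithium 2,6,6-trimethylcyclohex-1-en-1-olate (not isolated) | [Li+].[O-]C1=C(C)CCCC1(C)C | intermediate
4 | prop-2-en-1-yl 2,6,6-trimethylcyclohex-1-en-1-yl carbonate | C=CCOC(=O)OC1=C(C)CCCC1(C)C | intermediate
5 | (2R)-2,6,6-trimethyl-2-(prop-2-en-1-yl)cyclohexan-1-one | C=CC[C@@]1(C)CCCC(C)(C)C1=O | intermediate
6 | 2-[(1R)-1,3,3-trimethyl-2-oxocyclohexyl]acetaldehyde (not isolated) | O=CC[C@@]1(C)CCCC(C)(C)C1=O | intermediate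
7 | methyl 2-[(1R)-1,3,3-trimethyl-2-oxocyclohexyl]acetate | COC(=O)C[C@@]1(C)CCCC(C)(C)C1=O | intermediate
8 | methyl 2-[(1R)-1,3,3-trimethyl-2-methylidenecyclohexyl]acetate | COC(=O)C[C@@]1(C)CCCC(C)(C)C1=C | intermediate
9 | chloroacetyl chloride | ClCC(Cl)=O | starting material
10 | lithium enolate of 8 (not isolated) | [Li+].[O-]C(OC)=C[C@@]1(C)CCCC(C)(C)C1=C | intermediate
11 | methyl 4-chloro-3-oxo-2-[(1R)-1,3,3-trimethyl-2-methylidenecyclohexyl]butanoate (C2 epimers) | COC(=O)C(C(=O)CCl)[C@@]1(C)CCCC(C)(C)C1=C | intermediate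
12 | C7 α-keto radical derived from 11 (not isolated) | [CH2]C(=O)C(C(=O)OC)[C@@]1(C)CCCC(C)(C)C1=C | intermediate
13 | C5 tertiary radical of the closed bicycle (not isolated) | O=C1C(C(=O)OC)[C@@]2(C)CCCC(C)(C)[C]2CC1 | intermediate
14 | methyl (4aS,8aS)-5,5,8a-trimethyl-2-oxodecahydronaphthalene-1-carboxylate (trans-fused, C1 epimers) | O=C1C(C(=O)OC)[C@@]2(C)CCCC(C)(C)[C@@H]2CC1 | intermediate
15 | sodium enolate of 14 (not isolated) | [Na+].[O-]C1=C(C(=O)OC)[C@@]2(C)CCCC(C)(C)[C@@H]2CC1 | intermediate
16 | methyl (4aS,8aS)-5,5,8a-trimethyl-2-{[(trifluoromethyl)sulfonyl]oxy}-3,4,4a,5,6,7,8,8a-octahydronaphthalene-1-carboxylate | O=S(=O)(OC1=C(C(=O)OC)[C@@]2(C)CCCC(C)(C)[C@@H]2CC1)C(F)(F)F | intermediate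
17 | methyl (4aS,8aS)-2,5,5,8a-tetramethyl-3,4,4a,5,6,7,8,8a-octahydronaphthalene-1-carboxylate | CC1=C(C(=O)OC)[C@@]2(C)CCCC(C)(C)[C@@H]2CC1 | intermediate
18 | [(4aS,8aS)-2,5,5,8a-tetramethyl-3,4,4a,5,6,7,8,8a-octahydronaphthalen-1-yl]methanol | CC1=C(CO)[C@@]2(C)CCCC(C)(C)[C@@H]2CC1 | intermediate
19 | (4aS,8aS)-1-(bromomethyl)-2,5,5,8a-tetramethyl-3,4,4a,5,6,7,8,8a-octahydronaphthalene | CC1=C(CBr)[C@@]2(C)CCCC(C)(C)[C@@H]2CC1 | intermediate
20 | 2-methylprop-2-en-1-ol | C=C(C)CO | starting material
21 | dilithio dianion of 20 (not isolated) | [Li+].[Li+].[CH2-]C(=C)C[O-] | intermediate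
22 | 2-methylidene-4-[(4aS,8aS)-2,5,5,8a-tetramethyl-3,4,4a,5,6,7,8,8a-octahydronaphthalen-1-yl]butan-1-ol | CC1=C(CCC(=C)CO)[C@@]2(C)CCCC(C)(C)[C@@H]2CC1 | intermediate
23 | 2,2-dimethoxypropane-1,3-diol | COC(CO)(CO)OC | starting material
24 | 3-{[tert-butyl(dimethyl)silyl]oxy}-2,2-dimethoxypropan-1-ol | COC(CO)(CO[Si](C)(C)C(C)(C)C)OC | intermediate
25 | 3-{[tert-butyl(dimethyl)silyl]oxy}-2,2-dimethoxypropanal | COC(C=O)(CO[Si](C)(C)C(C)(C)C)OC | intermediate
26 | allylboronic acid pinacol ester | C=CCB1OC(C)(C)C(C)(C)O1 | starting material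
27 | pinacol borate ester of 28 (not isolated) | C=CC[C@@H](OB1OC(C)(C)C(C)(C)O1)C(OC)(OC)CO[Si](C)(C)C(C)(C)C | intermediate
28 | (3R)-1-{[tert-butyl(dimethyl)silyl]oxy}-2,2-dimethoxyhex-5-en-3-ol | C=CC[C@@H](O)C(OC)(OC)CO[Si](C)(C)C(C)(C)C | intermediate
29 | chloro[di(propan-2-yl)]silyl ether of 28 (not isolated) | C=CC[C@@H](O[Si](Cl)(C(C)C)C(C)C)C(OC)(OC)CO[Si](C)(C)C(C)(C)C | intermediate
30 | acyclic silaketal: di(propan-2-yl)silyl bis-ether of 28 (secondary O) and 22 (primary O) | CC1=C(CCC(=C)CO[Si](C(C)C)(C(C)C)O[C@H](CC=C)C(OC)(OC)CO[Si](C)(C)C(C)(C)C)[C@@]2(C)CCCC(C)(C)[C@@H]2CC1 | intermediate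
31 | (4R,6Z)-4-(2-{[tert-butyl(dimethyl)silyl]oxy}-1,1-dimethoxyethyl)-7-(2-Dec-ethyl)-2,2-di(propan-2-yl)-5,8-dihydro-4H-1,3,2-dioxasilocine | CC1=C(CC/C3=C/C[C@H](C(OC)(OC)CO[Si](C)(C)C(C)(C)C)O[Si](C(C)C)(C(C)C)OC3)[C@@]2(C)CCCC(C)(C)[C@@H]2CC1 | intermediate
32 | (3R,5Z)-8-Dec-1,3-dihydroxy-6-(hydroxymethyl)oct-5-en-2-one | CC1=C(CC/C(=C/C[C@@H](O)C(=O)CO)CO)[C@@]2(C)CCCC(C)(C)[C@@H]2CC1 | intermediate
33 | (3R,5Z)-1-{[tert-butyl(dimethyl)silyl]oxy}-6-({[tert-butyl(dimethyl)silyl]oxy}methyl)-8-Dec-3-hydroxyoct-5-en-2-one | CC1=C(CC/C(=C/C[C@@H](O)C(=O)CO[Si](C)(C)C(C)(C)C)CO[Si](C)(C)C(C)(C)C)[C@@]2(C)CCCC(C)(C)[C@@H]2CC1 | intermediate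
34 | (triphenylphosphoranylidene)ketene (Bestmann ylide) | O=C=C=P(c1ccccc1)(c1ccccc1)c1ccccc1 | starting material
35 | (triphenylphosphoranylidene)acetate ester of 33 at the C16 oxygen (not isolated) | CC1=C(CC/C(=C/C[C@@H](OC(=O)C=P(c3ccccc3)(c3ccccc3)c3ccccc3)C(=O)CO[Si](C)(C)C(C)(C)C)CO[Si](C)(C)C(C)(C)C)[C@@]2(C)CCCC(C)(C)[C@@H]2CC1 | intermediate
36 | (5R)-4-({[tert-butyl(dimethyl)silyl]oxy}methyl)-5-[(2Z)-3-({[tert-butyl(dimethyl)silyl]oxy}methyl)-5-Dec-pent-2-en-1-yl]furan-2(5H)-one | CC1=C(CC/C(=C/C[C@H]3OC(=O)C=C3CO[Si](C)(C)C(C)(C)C)CO[Si](C)(C)C(C)(C)C)[C@@]2(C)CCCC(C)(C)[C@@H]2CC1 | intermediate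
37 | 16-epi-luffarin L, (5R)-4-(hydroxymethyl)-5-[(2Z)-3-(hydroxymethyl)-5-Dec-pent-2-en-1-yl]furan-2(5H)-one | CC1=C(CC/C(=C/C[C@H]2OC(=O)C=C2CO)CO)[C@@]2(C)CCCC(C)(C)[C@@H]2CC1 | target

Total step count: 20. Longest linear sequence: 17 (steps 1–11, then 15–20); steps 12–14 make the C14–C17 fragment 28.

Steps most likely to fail

Step 6 (key step). The α-keto radical may take hydrogen from the stannane before it cyclises, and hydrogen delivery to the C5 radical may occur on the wrong face and give the cis ring fusion. The fallback separates ring closure from reduction and still forms the C6–C7 bond. From 11, halide exchange (NaI, acetone) would give methyl 4-iodo-3-oxo-2-[(1R)-1,3,3-trimethyl-2-methylidenecyclohexyl]butanoate F1. Iodine atom-transfer cyclisation ((Bu3Sn)2 cat., hν, PhH), which has no hydrogen donor present, should give methyl (8aR)-4a-iodo-5,5,8a-trimethyl-2-oxodecahydronaphthalene-1-carboxylate F2. Elimination with DBU can only occur towards C6 and should give methyl (8aR)-5,5,8a-trimethyl-2-oxo-1,2,3,5,6,7,8,8a-octahydronaphthalene-1-carboxylate F3. Hydrogenation (H2, PtO2, AcOH) from the face away from the C10 methyl returns to 14.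

Step 4. The bulky titanium–zinc reagent may fail to add to the doubly neopentyl carbonyl, or the methylenation may be so slow that side reactions take over. The fallback moves the olefination before the ester is made. From 5, Wittig methylenation (Ph3PCH3Br, KOt-Bu, toluene, 90 °C) would give (1R)-1,3,3-trimethyl-2-methylidene-1-(prop-2-en-1-yl)cyclohexane F4. Lemieux–Johnson cleavage (OsO4 cat., NaIO4, 2,6-lutidine, dioxane/H2O) of the unhindered monosubstituted alkene only should give 2-[(1R)-1,3,3-trimethyl-2-methylidenecyclohexyl]acetaldehyde F5. Pinnick oxidation gives 2-[(1R)-1,3,3-trimethyl-2-methylidenecyclohexyl]acetic acid F6, and esterification with TMSCHN2 returns to 8.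

Step 19. The basic ylide at 90 °C may enolise the α-ketol before the Wittig closure, which would epimerise C16 or shift the ketol. The fallback replaces the thermal Wittig closure by a low-temperature Horner–Wadsworth–Emmons closure. From 33, esterification with diethylphosphonoacetic acid (EDC, DMAP, CH2Cl2, 0 °C) would give the C16 diethylphosphonoacetate of 33 F7. Intramolecular olefination under Masamune–Roush conditions (LiCl, iPr2NEt, MeCN, 0 °C) returns to 36.

Further compounds

F1 | step 6 | methyl 4-iodo-3-oxo-2-[(1R)-1,3,3-trimethyl-2-methylidenecyclohexyl]butanoate | COC(=O)C(C(=O)CI)[C@@]1(C)CCCC(C)(C)C1=C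
F2 | step 6 | methyl (8aR)-4a-iodo-5,5,8a-trimethyl-2-oxodecahydronaphthalene-1-carboxylate | O=C1C(C(=O)OC)[C@@]2(C)CCCC(C)(C)C2(I)CC1
F3 | step 6 | methyl (8aR)-5,5,8a-trimethyl-2-oxo-1,2,3,5,6,7,8,8a-octahydronaphthalene-1-carboxylate | O=C1C(C(=O)OC)[C@@]2(C)CCCC(C)(C)C2=CC1
F4 | step 4 | (1R)-1,3,3-trimethyl-2-methylidene-1-(prop-2-en-1-yl)cyclohexane | C=CC[C@@]1(C)CCCC(C)(C)C1=C
F5 | step 4 | 2-[(1R)-1,3,3-trimethyl-2-methylidenecyclohexyl]acetaldehyde | O=CC[C@@]1(C)CCCC(C)(C)C1=C
F6 | step 4 | 2-[(1R)-1,3,3-trimethyl-2-methylidenecyclohexyl]acetic acid | OC(=O)C[C@@]1(C)CCCC(C)(C)C1=C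
F7 | step 19 | C16 diethylphosphonoacetate of 33 | CC1=C(CC/C(=C/C[C@@H](OC(=O)CP(=O)(OCC)OCC)C(=O)CO[Si](C)(C)C(C)(C)C)CO[Si](C)(C)C(C)(C)C)[C@@]2(C)CCCC(C)(C)[C@@H]2CC1
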